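**Retrosynthetic overview**
1. 17 ⇒ PT-sulfone 15 + dienal 16: the acid- and oxidant-labile triene is made last, by Julia–Kocienski olefination at C-9'=C-10' of the side chain; 15 comes from chloride 13.
2. Ring B (1,2-dioxane) ⇒ butenolide 11 + H2O2: the C-3–O bond by a catalyst-controlled Markovnikov hydroperoxidation of the 1,1-disubstituted alkene (key step), the C-7a–O bond by intramolecular peroxy-Michael addition.
3. Ring A (butenolide) ⇒ α-hydroxy aldehyde 9 + Ph3P=C=C=O; 9 ⇐ diol 8 ⇐ (R)-2-methylglycidol 5 opened at CH2 by the alkenyl Grignard from 4.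
4. 4 ⇐ 1-bromo-8-chlorooctane 1 + 2,3-dibromopropene 2; the chloride is the latent sulfone.
5. Ring order: ring A (lactone) first, then ring B (dioxane).

Assumption: reagents named without a number are bought; the sense of induction of the new catalyst cannot be predicted, so the IDPi enantiomer used is the one a short screen shows to give (S) at the new peroxide carbon.

Step 1
Reactants: 1 1-bromo-8-chlorooctane; 2 2,3-dibromoprop-1-ene
Product: 4 2-bromo-11-chloroundec-1-ene, via 8-chlorooctylmagnesium bromide 3 (not isolated)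
Conditions: Mg, THF, 30 °C; then 2 (1.3 equiv), CuI (5 mol%), THF, −10 to 20 °C
Reagents that add atoms: none
Why: Mg inserts into C–Br far faster than into C–Cl, and the copper-catalysed Grignard allylic substitution of 2,3-dibromopropene (SN2 and SN2' give the same product) is the classical route to 2-bromo-1-alkenes.

Step 2
Reactants: 4 2-bromo-11-chloroundec-1-ene; 5 (R)-2-methylglycidol
Product: 8 (2S)-13-chloro-2-methyl-4-methylidenetridecane-1,2-diol, via alkenyllithium 6 (not isolated), via alkenylmagnesium bromide 7 (not isolated)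
Conditions: 4 (2.3 equiv), t-BuLi (4.6 equiv), Et2O, −78 °C; MgBr2·OEt2 (2.3 equiv); then CuI (10 mol%), 5 (1.0 equiv), THF, −30 to 0 °C; aq NH4Cl
Reagents that add atoms: none
Why: Bromine–lithium exchange spares the primary chloride, one equivalent of 7 deprotonates the hydroxyl, and the copper-catalysed Grignard epoxide opening (SN2 at the CH2 terminus) leaves the quaternary carbinol centre of 5 untouched, so it becomes C-4a with the required configuration.

Step 3
Reactants: 8 (2S)-13-chloro-2-methyl-4-methylidenetridecane-1,2-diol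
Product: 9 (2S)-13-chloro-2-hydroxy-2-methyl-4-methylidenetridecanal
Conditions: SO3·pyridine, DMSO, i-Pr2NEt, CH2Cl2, 0 °C
Reagents that add atoms: none
Why: Parikh–Doering oxidation converts only the primary alcohol (the tertiary one cannot be oxidised), avoids glycol cleavage and cannot epimerise the quaternary centre.

Step 4
Reactants: 9 (2S)-13-chloro-2-hydroxy-2-methyl-4-methylidenetridecanal
Product: 11 (5S)-5-(11-chloro-2-methylideneundecyl)-5-methylfuran-2(5H)-one, via acyl ylide ester 10 (not isolated)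
Conditions: Ph3P=C=C=O (1.2 equiv), toluene, 90 °C
Reagents that add atoms: (triphenylphosphoranylidene)ketene (Bestmann ylide), O=C=C=P(c1ccccc1)(c1ccccc1)c1ccccc1
Why: The tertiary hydroxyl adds to the cumulated ylide and the resulting stabilised ylide ester closes ring A by intramolecular Wittig reaction with the neighbouring aldehyde (Bestmann butenolide synthesis), the ring enforcing the cis alkene.

Step 5
Reactants: 11 (5S)-5-(11-chloro-2-methylideneundecyl)-5-methylfuran-2(5H)-one
Product: 13 (3S,4aS,7aS)-3-(9-chlorononyl)-3,4a-dimethyl-4,4a,7,7a-tetrahydro-3H-furo[3,2-c][1,2]dioxin-6-one, via tertiary hydroperoxide 12 (not isolated)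
Conditions: chiral IDPi acid HN[P(=NSO2CF3)(O2C20H10Ar2)]2 (Ar = 3,5-(CF3)2C6H3; the hand that delivers 12; 5 mol%), anhydrous H2O2 (3 equiv), CHCl3–cyclohexane, 0 °C; aqueous wash; then Et2NH (0.3 equiv), CF3CH2OH, 20 °C
Reagents that add atoms: hydrogen peroxide, OO
Why: Proposed new method: the confined, strongly acidic chiral imidodiphosphorimidate protonates only the electron-rich 1,1-dialkyl alkene inside its pocket while hydrogen-bonded H2O2 (an α-effect nucleophile) collapses on the developing tertiary cation in a concerted asynchronous Markovnikov addition, so the catalyst rather than the remote centre of ring A selects the alkene face and sets the tertiary C–OO centre (C-3, S) in 12, after which the known amine-catalysed 6-exo peroxy-Michael addition onto the butenolide closes ring B cis-fused and fixes C-7a from C-4a; the closest known reaction types are the IDPi-catalysed asymmetric intramolecular hydroalkoxylation and hydrolactonization of unactivated 1,1-disubstituted alkenes and the racemic strong-acid perhydrolysis of such alkenes to tertiary hydroperoxides.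

Step 6
Reactants: 13 (3S,4aS,7aS)-3-(9-chlorononyl)-3,4a-dimethyl-4,4a,7,7a-tetrahydro-3H-furo[3,2-c][1,2]dioxin-6-one
Product: 14 (3S,4aS,7aS)-3,4a-dimethyl-3-{9-[(1-phenyl-1H-tetrazol-5-yl)sulfanyl]nonyl}-4,4a,7,7a-tetrahydro-3H-furo[3,2-c][1,2]dioxin-6-one
Conditions: sodium 1-phenyl-1H-tetrazole-5-thiolate (1.5 equiv), NaI (0.1 equiv), DMF, 50 °C
Reagents that add atoms: sodium 1-phenyl-1H-tetrazole-5-thiolate, [Na+].[S-]c1nnnn1-c1ccccc1
Why: Iodide-relayed SN2 displacement of the primary chloride by a soft, essentially non-basic thiolate leaves the base-sensitive β-peroxy lactone and the dialkyl peroxide alone.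

Step 7
Reactants: 14 (3S,4aS,7aS)-3,4a-dimethyl-3-{9-[(1-phenyl-1H-tetrazol-5-yl)sulfanyl]nonyl}-4,4a,7,7a-tetrahydro-3H-furo[3,2-c][1,2]dioxin-6-one
Product: 15 (3S,4aS,7aS)-3,4a-dimethyl-3-{9-[(1-phenyl-1H-tetrazol-5-yl)sulfonyl]nonyl}-4,4a,7,7a-tetrahydro-3H-furo[3,2-c][1,2]dioxin-6-one
Conditions: m-CPBA (2.3 equiv), NaHCO3, CH2Cl2, 0 to 20 °C
Reagents that add atoms: 3-chloroperoxybenzoic acid (m-CPBA), OOC(=O)c1cccc(Cl)c1
Why: Electrophilic peracid oxidation of sulfide to sulfone does not touch dialkyl peroxides, the lactone or the stereocentres (sulfide-to-sulfone oxidation).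

Step 8
Reactants: 15 (3S,4aS,7aS)-3,4a-dimethyl-3-{9-[(1-phenyl-1H-tetrazol-5-yl)sulfonyl]nonyl}-4,4a,7,7a-tetrahydro-3H-furo[3,2-c][1,2]dioxin-6-one; 16 (2E,4E)-hepta-2,4-dienal
Product: 17 (3S,4aS,7aS)-3-[(9E,11E,13E)-hexadeca-9,11,13-trien-1-yl]-3,4a-dimethyl-4,4a,7,7a-tetrahydro-3H-furo[3,2-c][1,2]dioxin-6-one
Conditions: KN(SiMe3)2 (1.05 equiv) added to 15 + 16 (1.3 equiv), DME, −60 to 20 °C; aq NH4Cl
Reagents that add atoms: none
Why: Julia–Kocienski olefination in Barbier mode: the sulfonyl carbanion (more acidic than the lactone α-CH2) is trapped by the enal as it forms, and Smiles rearrangement with anti-elimination gives the new (E)-alkene, while the two (E)-alkenes of 16 and the three ring stereocentres are not involved.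

**Compound list**
1 | 1-bromo-8-chlorooctane | ClCCCCCCCCBr | starting material
2 | 2,3-dibromoprop-1-ene | BrCC(Br)=C | starting material
3 | 8-chlorooctylmagnesium bromide | ClCCCCCCCC[Mg]Br | intermediate
4 | 2-bromo-11-chloroundec-1-ene | ClCCCCCCCCCC(Br)=C | intermediate
5 | (R)-2-methylglycidol, [(2R)-2-methyloxiran-2-yl]methanol | C[C@@]1(CO)CO1 | starting material
6 | (11-chloroundec-1-en-2-yl)lithium | [Li]C(=C)CCCCCCCCCCl | intermediate
7 | (11-chloroundec-1-en-2-yl)magnesium bromide | Br[Mg]C(=C)CCCCCCCCCCl | intermediate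
8 | (2S)-13-chloro-2-methyl-4-methylidenetridecane-1,2-diol | ClCCCCCCCCCC(=C)C[C@](CO)(C)O | intermediate
9 | (2S)-13-chloro-2-hydroxy-2-methyl-4-methylidenetridecanal | ClCCCCCCCCCC(=C)C[C@](C=O)(C)O | intermediate
10 | (2S)-13-chloro-2-methyl-4-methylidene-1-oxotridecan-2-yl (triphenylphosphoranylidene)acetate | ClCCCCCCCCCC(=C)C[C@](C=O)(C)OC(=O)C=P(c1ccccc1)(c1ccccc1)c1ccccc1 | intermediate
11 | (5S)-5-(11-chloro-2-methylideneundecyl)-5-methylfuran-2(5H)-one | ClCCCCCCCCCC(=C)C[C@]1(C)OC(=O)C=C1 | intermediate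
12 | (5S)-5-[(2S)-11-chloro-2-hydroperoxy-2-methylundecyl]-5-methylfuran-2(5H)-one | ClCCCCCCCCC[C@@](OO)(C)C[C@]1(C)OC(=O)C=C1 | intermediate
13 | (3S,4aS,7aS)-3-(9-chlorononyl)-3,4a-dimethyl-4,4a,7,7a-tetrahydro-3H-furo[3,2-c][1,2]dioxin-6-one (cis-fused) | ClCCCCCCCCC[C@@]1(C)C[C@]2(C)OC(=O)C[C@@H]2OO1 | intermediate
14 | (3S,4aS,7aS)-3,4a-dimethyl-3-{9-[(1-phenyl-1H-tetrazol-5-yl)sulfanyl]nonyl}-4,4a,7,7a-tetrahydro-3H-furo[3,2-c][1,2]dioxin-6-one | c1ccc(cc1)-n1nnnc1SCCCCCCCCC[C@@]1(C)C[C@]2(C)OC(=O)C[C@@H]2OO1 | intermediate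
15 | (3S,4aS,7aS)-3,4a-dimethyl-3-{9-[(1-phenyl-1H-tetrazol-5-yl)sulfonyl]nonyl}-4,4a,7,7a-tetrahydro-3H-furo[3,2-c][1,2]dioxin-6-one | O=S(=O)(CCCCCCCCC[C@@]1(C)C[C@]2(C)OC(=O)C[C@@H]2OO1)c1nnnn1-c1ccccc1 | intermediate
16 | (2E,4E)-hepta-2,4-dienal | CC/C=C/C=C/C=O | starting material
17 | (3S,4aS,7aS)-3-[(9E,11E,13E)-hexadeca-9,11,13-trien-1-yl]-3,4a-dimethyl-4,4a,7,7a-tetrahydro-3H-furo[3,2-c][1,2]dioxin-6-one | CC/C=C/C=C/C=C/CCCCCCCC[C@@]1(C)C[C@]2(C)OC(=O)C[C@@H]2OO1 | target

**Step count and risks**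
Total steps: 8. Longest linear sequence: 8 (1 → 17).

Steps most likely to fail:

Step 5 (new asymmetric hydroperoxidation; risks are low conversion, poor face selectivity or acid-mediated epimerisation of the hydroperoxide). The fallback sets out from 11 and comes back at 13. Mukaiyama–Isayama hydroperoxysilylation (Co(thd)2 [thd = 2,2,6,6-tetramethylheptane-3,5-dionate], divalent cobalt, O2, Et3SiH, ClCH2CH2Cl, 20 °C) adds H and Et3SiOO across the 1,1-disubstituted alkene through a free tertiary radical. It gives the triethylsilyl peroxide F1 as a roughly 1:1 mixture at the new centre. Catalytic HCl in MeOH frees hydroperoxide 12 together with its epimer, the (2R)-hydroperoxide F2. Et2NH in CF3CH2OH cyclises both, and 13 is separated by chromatography from the (3R)-dioxane F3. This route is unselective but uses only known chemistry.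

Step 8 (the β-peroxy lactone meets a strong base; E/Z control with an enal is variable). The fallback sets out from 13 and comes back at 17, reversing the polarity so that the peroxylactone carries the aldehyde. NaI in acetone gives the iodide F4, and Me3N–O with NaHCO3 in DMSO (Ganem oxidation) gives the aldehyde F5. Separately, 16 is reduced (NaBH4, MeOH) to (2E,4E)-hepta-2,4-dien-1-ol F6, converted with PBr3 (Et2O, 0 °C) into (2E,4E)-1-bromohepta-2,4-diene F7, and quaternised with PBu3 to the tributylphosphonium bromide F8. The ylide from F8 (KOt-Bu, THF, −78 °C), preformed so that no free base meets the lactone, reacts with F5 in an (E)-selective allylic tributylphosphonium Wittig reaction to give 17. A trace of I2 then equilibrates any (9Z)-isomer to all-E.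

Step 4 (slow addition of a hindered tertiary alcohol to the ylide; α-ketol rearrangement or oligomerisation of 9 on heating). The fallback sets out from 9 and comes back at 11. Still–Gennari olefination ((CF3CH2O)2P(O)CH2CO2Me, KN(SiMe3)2, 18-crown-6, THF, −78 °C) gives the (Z)-hydroxy enoate F9, which lactonises to 11 with catalytic p-TsOH in CH2Cl2.

**Further compounds**
F1 | step 5 | (5S)-5-[11-chloro-2-methyl-2-(triethylsilylperoxy)undecyl]-5-methylfuran-2(5H)-one (mixture of epimers at side-chain C-2) | ClCCCCCCCCCC(C)(OO[Si](CC)(CC)CC)C[C@]1(C)OC(=O)C=C1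
F2 | step 5 | (5S)-5-[(2R)-11-chloro-2-hydroperoxy-2-methylundecyl]-5-methylfuran-2(5H)-one | ClCCCCCCCCC[C@](OO)(C)C[C@]1(C)OC(=O)C=C1
F3 | step 5 | (3R,4aS,7aS)-3-(9-chlorononyl)-3,4a-dimethyl-4,4a,7,7a-tetrahydro-3H-furo[3,2-c][1,2]dioxin-6-one | ClCCCCCCCCC[C@]1(C)C[C@]2(C)OC(=O)C[C@@H]2OO1
F4 | step 8 | (3S,4aS,7aS)-3-(9-iodononyl)-3,4a-dimethyl-4,4a,7,7a-tetrahydro-3H-furo[3,2-c][1,2]dioxin-6-one | ICCCCCCCCC[C@@]1(C)C[C@]2(C)OC(=O)C[C@@H]2OO1
F5 | step 8 | 9-[(3S,4aS,7aS)-3,4a-dimethyl-6-oxo-4,4a,7,7a-tetrahydro-3H-furo[3,2-c][1,2]dioxin-3-yl]nonanal | O=CCCCCCCCC[C@@]1(C)C[C@]2(C)OC(=O)C[C@@H]2OO1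
F6 | step 8 | (2E,4E)-hepta-2,4-dien-1-ol | CC/C=C/C=C/CO
F7 | step 8 | (2E,4E)-1-bromohepta-2,4-diene | CC/C=C/C=C/CBr
F8 | step 8 | tributyl[(2E,4E)-hepta-2,4-dien-1-yl]phosphonium bromide | CC/C=C/C=C/C[P+](CCCC)(CCCC)CCCC.[Br-]
F9 | step 4 | methyl (2Z,4S)-15-chloro-4-hydroxy-4-methyl-6-methylidenepentadec-2-enoate | ClCCCCCCCCCC(=C)C[C@](/C=C\C(=O)OC)(C)O
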